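All constants stand for no real mixture; no experiment stands behind them.

The reading I wanted was the one at 2.5 min: how much of the charged first end groups then stood as over-reaction product in each of these flasks.

| setting | eta | epsilon | delta | theta | zeta |
|---|---|---|---|---|---|
| first end groups | 0.020 M | 0.020 M | 0.020 M | 0.020 M (fed, over 1.5 min) | 0.020 M |
| second end groups | 0.0204 M | 0.0204 M (fed, over 10 s) | 0.0204 M (fed, over 1.5 min) | 0.0204 M | 0.0204 M (in portions, 4, over 1.5 min) |
| time | 2.5 min | 2.5 min | 2.5 min | 2.5 min | 2.5 min |
| remark | everything together at the start | all else is in the flask from the start; the feed brings no volume worth counting | all else is in the flask from the start; the feed brings no volume worth counting | all else is in the flask from the start; the feed brings no volume worth counting | first portion at the start, last at 1.5 min |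

    first end groups + second end groups → links (k1 = 7.7 M⁻¹ s⁻¹)
    links → over-reaction product (k2 = 0.12 s⁻¹)
    first end groups ⇌ dormant form (K3 = 0.33, k3 = 0.63 s⁻¹)
    first end groups + links → side product (k4 = 20 M⁻¹ s⁻¹)

- percent here means first end groups units held: one side product counts as two
- run time (eta): 2.5 min

* which flask leads in amount of over-reaction product, in percent of the first end groups charged ("all alike" within 1.5 percentage points) (eta / epsilon / delta / theta / zeta / all alike)
* how much over-reaction product is there at the end, in percent of the first end groups charged: eta
* how much over-reaction product is there at the end, in percent of the first end groups charged: epsilon
* how much over-reaction product is there at the end, in percent of the first end groups charged: delta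
* how much over-reaction product is there at the end, in percent of the first end groups charged: theta
* how much over-reaction product is there at the end, in percent of the first end groups charged: zeta

I reckoned with one quantity. A link leaves by two exits: it turns by itself into over-reaction product, or a free first end group takes it into side product, and that second exit spends a further first end group. So the units of charge consumed split between the two products in the ratio of the link's own rate constant to twice the side constant times the free first end groups. The two shares are equal at the break-even level 15.0%, the free first end groups, as a fraction of the charge, at which over-reaction product and side product gain alike. The local yield (a selectivity factor) is then one over one plus free level over break-even level.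

In the first instants the exchange with the dormant form relaxes with a half-life of 0.273 s in theta, against 0.074 min for first end groups by link formation in eta. So I took that exchange as balanced, with a fraction 0.752 of the pair, first end groups plus dormant form, free.

In the middle the recipes part. In delta and zeta second end groups arrive over 1.5 min, far longer than the 0.096 min half-life of links by step 2 in eta, so I let links keep pace and the free level fall with the pair. Integrating the yield from full charge to nothing, with the ratio 5.01 of the starting free level to break-even, gives 35.8%. I put delta at 35.8% and zeta at 35.8%. In eta first end groups go to links with a half-life of 0.074 min, shorter than the 0.096 min of links by step 2, so I let the free level drop before links build up, and I took 35.8% as a floor for eta. For epsilon, whose feed of 10 s is far shorter than 1.5 min, I took 35.8% as a floor too. In theta I put the free level where feed and link formation balance, near 7.07%, below the break-even level, which gives 68.0% with second end groups taken as charged, a figure I held to be high since they thin out. So I expected theta to lead. At the end comes the tail after the feed, which I did not reckon.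

The forecast gave 43% for eta, 42% for epsilon, 38% for delta, 56% for theta and 39% for zeta, with theta leading, on the ground that “feeding the first end groups slowly into excess second end groups keeps that contact lowest”, and for theta my figure stood higher than the forecast's.

The simulation put theta ahead: 41.9% for eta, 41.2% for epsilon, 37.2% for delta, 63.1% for theta, 36.8% for zeta. At 0.875 min in theta, links were going to over-reaction product 3.5 times as fast as to side product. With the break-even level, that reading puts free first end groups in theta at that moment at 8.57% of the charge, above my figure, and the local yield at 63.6%.

A neighbour of theta holds 0.035 M of second end groups. By the same reckoning the break-even level in that neighbour is unchanged, the free level comes to 4.12%, and the yield to 78.5%. The simulation gave 77.5% there.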